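Ring A of the isocoumarin is disconnected across C6–C7, C8–C8a and C5–C6. Its contiguous pattern (C1 carboxyl on C8a, aryloxy on C8, hydrogen on C7, hydroxyl on C6, carbon arm on C4a) maps onto an ester-substituted vinylketene and an aryl ethynyl ether that already holds the ring B oxygen. One photochemical Wolff rearrangement/benzannulation operation therefore builds the hindered 2-aryloxy-4-hydroxy-6-methylbenzoate with the diaryl ether in place and without any aryl C–O coupling. Its precursors are ethyl 2-diazo-4-methyl-3-oxopent-4-enoate, reached by diazoacetate aldol addition and oxidation so that no polymerisable vinyl keto ester is handled, and 1-(ethynyloxy)-2,4-dimethoxy-6-pentylbenzene. Lateral lithiation, acylation, enol lactonisation and demethylation complete the target.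

Key step: step 7

Assumption: the ester alkyl group is a spectator that leaves as the alcohol at lactonisation, so the ethyl ester is carried (ethyl diazoacetate is the readily purchased diazoacetate); N-methoxy-N-methylhexanamide is taken as a catalogue reagent; the target has no stereocentre.

Step 1
Reactants: 1 1,3-dimethoxy-5-pentylbenzene (olivetol dimethyl ether)
Product: 3 2,4-dimethoxy-6-pentylbenzaldehyde, via aryl iminium chloride 2 (not isolated)
Conditions: POCl3, DMF, 0 → 60 °C; then H2O
Reagents that add atoms: N,N-dimethylformamide, CN(C)C=O; water, O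
Why: Vilsmeier–Haack formylation: the chloroiminium electrophile attacks the ring carbon para to one methoxy group and ortho to the other, next to the pentyl chain, in preference to the more crowded carbon between the two methoxy groups, and water hydrolyses the iminium salt to the aldehyde.

Step 2
Reactants: 3 2,4-dimethoxy-6-pentylbenzaldehyde
Product: 5 2,4-dimethoxy-6-pentylphenol, via 2,4-dimethoxy-6-pentylphenyl formate 4 (not isolated)
Conditions: mCPBA, CH2Cl2, 0 °C → rt; then K2CO3 (cat.), MeOH, rt
Reagents that add atoms: 3-chloroperoxybenzoic acid (mCPBA), O=C(OO)c1cccc(Cl)c1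
Why: Baeyer–Villiger oxidation of an electron-rich benzaldehyde (Dakin-type) proceeds by aryl migration to the formate, which base-catalysed methanolysis cleaves to the phenol without touching the methyl ethers.

Step 3
Reactants: 5 2,4-dimethoxy-6-pentylphenol; 6 trichloroethylene
Product: 8 1-{[(E)-1,2-dichloroethenyl]oxy}-2,4-dimethoxy-6-pentylbenzene, via dichloroacetylene 7 (not isolated)
Conditions: K2CO3, DMF, 70 °C
Reagents that add atoms: none
Why: Elimination–addition: K2CO3 converts trichloroethylene into dichloroacetylene, and anti addition of the phenoxide and a proton across this haloalkyne gives the (E)-1,2-dichlorovinyl ether, a reaction that tolerates ortho-substituted phenols.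

Step 4
Reactants: 8 1-{[(E)-1,2-dichloroethenyl]oxy}-2,4-dimethoxy-6-pentylbenzene
Product: 11 1-(ethynyloxy)-2,4-dimethoxy-6-pentylbenzene, via chloroethynyl aryl ether 9 (not isolated), via lithium aryloxyacetylide 10 (not isolated)
Conditions: n-BuLi (2.2 equiv), THF, −78 → −40 °C; then H2O, −78 °C
Reagents that add atoms: none
Why: Dehydrochlorination to the chloroalkynyl ether and chlorine–lithium exchange with the second equivalent of n-BuLi give the lithium acetylide, whose protonation delivers the terminal ynol ether (the standard dichlorovinyl ether route to alkynyl ethers), the two ortho substituents shielding the sensitive O–C≡C unit.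

Step 5
Reactants: 12 ethyl diazoacetate; 13 methacrolein
Product: 15 ethyl 2-diazo-3-hydroxy-4-methylpent-4-enoate (racemic), via ethyl lithiodiazoacetate 14 (not isolated)
Conditions: LiN(iPr)2, THF, −78 °C; then 13; AcOH, −78 °C
Reagents that add atoms: none
Why: Aldol-type 1,2-addition of lithiated ethyl diazoacetate to the aldehyde is fast at −78 °C and outruns dipolar cycloaddition to the enal; the new carbinol centre forms racemic and needs no control because step 6 oxidises it.

Step 6
Reactants: 15 ethyl 2-diazo-3-hydroxy-4-methylpent-4-enoate (racemic)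
Product: 16 ethyl 2-diazo-4-methyl-3-oxopent-4-enoate
Conditions: IBX, DMSO, rt
Reagents that add atoms: none
Why: IBX oxidation of the secondary allylic alcohol of an α-diazo-β-hydroxy ester leaves the acceptor-stabilised diazo group intact, and since the diazo carbon is already in place the vinyl ketone has no acidic methylene for Michael self-addition.

Step 7
Reactants: 16 ethyl 2-diazo-4-methyl-3-oxopent-4-enoate (1.3 equiv); 11 1-(ethynyloxy)-2,4-dimethoxy-6-pentylbenzene
Product: 21 ethyl 2-(2,4-dimethoxy-6-pentylphenoxy)-4-hydroxy-6-methylbenzoate, via vinylketene 17 (not isolated), via cyclobutenone 18 (not isolated), via dienylketene 19 (not isolated), via cyclohexadienone 20 (not isolated)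
Conditions: hν (medium-pressure Hg lamp through Pyrex, λ > 300 nm), degassed ClCH2CH2Cl, 20 °C; then 80 °C
Reagents that add atoms: none
Why: Proposed new method: light expels N2 from 16 and the isopropenyl group migrates (Wolff rearrangement) to give vinylketene 17, whose electrophilic ketene carbon (future C6) is attacked by the nucleophilic CH terminus of ynol ether 11 (future C7) while the aryloxy-bearing carbon (future C8) bonds to the ester-bearing carbon (future C8a), a [2+2] cycloaddition that gives cyclobutenone 18. Warming opens 18 by reversible 4π electrocyclic cleavage to dienylketene 19, and ring A is closed by thermal disrotatory 6π electrocyclisation (six-membered carbocycle, C5–C6 bond) to dienone 20, which enolises irreversibly to phenol 21. The closest known reaction type is the Danheiser benzannulation in its photochemical Wolff variant, established for vinylketenes without an ester substituent and for alkoxy- and siloxyalkynes, but not for an ester-bearing vinylketene or an aryl ethynyl ether. No stereocentre remains in 21; the quaternary centre of 18 forms racemic and is erased on ring opening. The step needs periselectivity for [2+2] at the ketene C=C over hetero-[4+2] through the ester carbonyl and over oxa-6π closure of the wrong rotamer of 19, which the weak heterodiene character of an ester, the reversibility of the ring opening and the aromatisation sink should provide; the regiochemistry follows from the polarisation of the ynol ether, whose oxygen stabilises positive charge on the carbon that becomes C8.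

Step 8
Reactants: 21 ethyl 2-(2,4-dimethoxy-6-pentylphenoxy)-4-hydroxy-6-methylbenzoate
Product: 22 ethyl 2-(2,4-dimethoxy-6-pentylphenoxy)-4-methoxy-6-methylbenzoate
Conditions: MeI, K2CO3, acetone, reflux
Reagents that add atoms: iodomethane, CI
Why: Williamson etherification of the unhindered phenol para to the ester; the di-ortho-substituted ethyl ester and the diaryl ether are inert to K2CO3 and MeI.

Step 9
Reactants: 22 ethyl 2-(2,4-dimethoxy-6-pentylphenoxy)-4-methoxy-6-methylbenzoate; 23 N-methoxy-N-methylhexanamide
Product: 26 ethyl 2-(2,4-dimethoxy-6-pentylphenoxy)-4-methoxy-6-(2-oxoheptyl)benzoate, via lithiated toluate 24 (not isolated), via lithium hemiaminal alkoxide 25 (not isolated)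
Conditions: LiN(iPr)2, THF, −78 °C; then 23, −78 → −20 °C; aq. HCl
Reagents that add atoms: none
Why: Lateral lithiation of the ortho-toluate gives an ester-stabilised benzylic anion (the flanked ester resists self-condensation at −78 °C), and acylation by the Weinreb amide stops at the chelated, racemic tetrahedral adduct, so the ketone is released only on acidic quench and is neither enolised nor attacked twice.

Step 10
Reactants: 26 ethyl 2-(2,4-dimethoxy-6-pentylphenoxy)-4-methoxy-6-(2-oxoheptyl)benzoate
Product: 27 8-(2,4-dimethoxy-6-pentylphenoxy)-6-methoxy-3-pentyl-1H-isochromen-1-one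
Conditions: TsOH·H2O (cat.), toluene, reflux
Reagents that add atoms: none
Why: Acid-catalysed enol lactonisation: the enol oxygen of the benzylic ketone attacks the adjacent ester in a six-membered transition state and ethanol is expelled, the conjugated isocoumarin being the thermodynamic sink.

Step 11
Reactants: 27 8-(2,4-dimethoxy-6-pentylphenoxy)-6-methoxy-3-pentyl-1H-isochromen-1-one
Product: 29 8-(2,4-dihydroxy-6-pentylphenoxy)-6-hydroxy-3-pentyl-1H-isochromen-1-one (target), via tris(dibromoboryl) ether 28 (not isolated)
Conditions: BBr3 (6 equiv), CH2Cl2, −78 °C → rt; then H2O, 0 °C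
Reagents that add atoms: none
Why: BBr3-mediated cleavage of aryl methyl ethers (bromide attack at the methyl of the boron-complexed ether) removes all three methyl groups while the diaryl ether and the conjugated lactone persist, and a cold acidic aqueous quench hydrolyses the aryl borates without base-induced acyl transfer to the neighbouring 2'-hydroxyl.

Compound list
1 | 1,3-dimethoxy-5-pentylbenzene (olivetol dimethyl ether) | CCCCCc1cc(OC)cc(OC)c1 | starting material
2 | N-[(2,4-dimethoxy-6-pentylphenyl)methylidene]-N-methylmethanaminium chloride (not isolated) | CCCCCc1cc(OC)cc(OC)c1C=[N+](C)C.[Cl-] | intermediate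
3 | 2,4-dimethoxy-6-pentylbenzaldehyde | CCCCCc1cc(OC)cc(OC)c1C=O | intermediate
4 | 2,4-dimethoxy-6-pentylphenyl formate (not isolated) | CCCCCc1cc(OC)cc(OC)c1OC=O | intermediate
5 | 2,4-dimethoxy-6-pentylphenol | CCCCCc1cc(OC)cc(OC)c1O | intermediate
6 | trichloroethylene | ClC=C(Cl)Cl | starting material
7 | dichloroacetylene (not isolated) | ClC#CCl | intermediate
8 | 1-{[(E)-1,2-dichloroethenyl]oxy}-2,4-dimethoxy-6-pentylbenzene | Cl/C=C(/Cl)Oc1c(OC)cc(OC)cc1CCCCC | intermediate
9 | 1-[(chloroethynyl)oxy]-2,4-dimethoxy-6-pentylbenzene (not isolated) | CCCCCc1cc(OC)cc(OC)c1OC#CCl | intermediate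
10 | lithium (2,4-dimethoxy-6-pentylphenoxy)acetylide (not isolated) | CCCCCc1cc(OC)cc(OC)c1OC#C[Li] | intermediate
11 | 1-(ethynyloxy)-2,4-dimethoxy-6-pentylbenzene | CCCCCc1cc(OC)cc(OC)c1OC#C | intermediate
12 | ethyl diazoacetate | CCOC(=O)C=[N+]=[N-] | starting material
13 | methacrolein | C=C(C)C=O | starting material
14 | ethyl lithiodiazoacetate (not isolated) | CCOC(=O)C([Li])=[N+]=[N-] | intermediate
15 | ethyl 2-diazo-3-hydroxy-4-methylpent-4-enoate (racemic) | CCOC(=O)C(=[N+]=[N-])C(O)C(C)=C | intermediate
16 | ethyl 2-diazo-4-methyl-3-oxopent-4-enoate | CCOC(=O)C(=[N+]=[N-])C(=O)C(C)=C | intermediate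
17 | ethyl 3-methyl-2-(oxomethylidene)but-3-enoate (vinylketene, not isolated) | CCOC(=O)C(=C=O)C(C)=C | intermediate
18 | ethyl 2-(2,4-dimethoxy-6-pentylphenoxy)-4-oxo-1-(prop-1-en-2-yl)cyclobut-2-ene-1-carboxylate (racemic, not isolated) | CCOC(=O)C1(C(C)=C)C(=O)C=C1Oc1c(OC)cc(OC)cc1CCCCC | intermediate
19 | ethyl (2Z)-3-(2,4-dimethoxy-6-pentylphenoxy)-5-oxo-2-(prop-1-en-2-yl)penta-2,4-dienoate (dienylketene, not isolated) | O=C=C/C(Oc1c(OC)cc(OC)cc1CCCCC)=C(\C(C)=C)C(=O)OCC | intermediate
20 | ethyl 6-(2,4-dimethoxy-6-pentylphenoxy)-2-methyl-4-oxocyclohexa-1,5-diene-1-carboxylate (not isolated) | CCOC(=O)C1=C(C)CC(=O)C=C1Oc1c(OC)cc(OC)cc1CCCCC | intermediate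
21 | ethyl 2-(2,4-dimethoxy-6-pentylphenoxy)-4-hydroxy-6-methylbenzoate | CCOC(=O)c1c(C)cc(O)cc1Oc1c(OC)cc(OC)cc1CCCCC | intermediate
22 | ethyl 2-(2,4-dimethoxy-6-pentylphenoxy)-4-methoxy-6-methylbenzoate | CCOC(=O)c1c(C)cc(OC)cc1Oc1c(OC)cc(OC)cc1CCCCC | intermediate
23 | N-methoxy-N-methylhexanamide | CCCCCC(=O)N(C)OC | starting material
24 | ethyl 2-(2,4-dimethoxy-6-pentylphenoxy)-6-(lithiomethyl)-4-methoxybenzoate (not isolated) | CCOC(=O)c1c(C[Li])cc(OC)cc1Oc1c(OC)cc(OC)cc1CCCCC | intermediate
25 | lithium alkoxide of ethyl 2-(2,4-dimethoxy-6-pentylphenoxy)-6-{2-hydroxy-2-[methoxy(methyl)amino]heptyl}-4-methoxybenzoate (racemic, not isolated) | CCCCCC(O[Li])(Cc1cc(OC)cc(Oc2c(OC)cc(OC)cc2CCCCC)c1C(=O)OCC)N(C)OC | intermediate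
26 | ethyl 2-(2,4-dimethoxy-6-pentylphenoxy)-4-methoxy-6-(2-oxoheptyl)benzoate | CCCCCC(=O)Cc1cc(OC)cc(Oc2c(OC)cc(OC)cc2CCCCC)c1C(=O)OCC | intermediate
27 | 8-(2,4-dimethoxy-6-pentylphenoxy)-6-methoxy-3-pentyl-1H-isochromen-1-one | CCCCCc1cc2cc(OC)cc(Oc3c(OC)cc(OC)cc3CCCCC)c2c(=O)o1 | intermediate
28 | 6-[(dibromoboranyl)oxy]-8-{2,4-bis[(dibromoboranyl)oxy]-6-pentylphenoxy}-3-pentyl-1H-isochromen-1-one (not isolated) | CCCCCc1cc2cc(OB(Br)Br)cc(Oc3c(OB(Br)Br)cc(OB(Br)Br)cc3CCCCC)c2c(=O)o1 | intermediate
29 | 8-(2,4-dihydroxy-6-pentylphenoxy)-6-hydroxy-3-pentyl-1H-isochromen-1-one | CCCCCc1cc2cc(O)cc(Oc3c(O)cc(O)cc3CCCCC)c2c(=O)o1 | target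

Total step count: 11. Longest linear sequence: 9 steps (steps 1–4 and 7–11, from compound 1).

Steps most likely to fail

1. Step 7. The ketene may be drained along other channels: hetero-[4+2] capture through the ester carbonyl, acylation of the phenol as it forms, or dimerisation. The aryloxyalkyne may also prove too weak a ketenophile, so that the [2+2] event does not compete. The fallback uses known aryl C–O coupling; it sets out from phenol 5 and returns at 22, bypassing steps 3–8. Purchased ethyl 2,4-dihydroxy-6-methylbenzoate F1 would be methylated selectively at the non-chelated 4-hydroxyl (MeI, K2CO3, acetone) to ethyl 2-hydroxy-4-methoxy-6-methylbenzoate F2. Tf2O and pyridine would convert this into ethyl 4-methoxy-2-methyl-6-{[(trifluoromethyl)sulfonyl]oxy}benzoate F3. Buchwald–Hartwig etherification of F3 with 5 (Pd(OAc)2, 2-di-tert-butylphosphino-2',4',6'-triisopropylbiphenyl, K3PO4, toluene, 100 °C) should then give 22.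

2. Step 4. The terminal alkynyl ether may be lost by hydration or oligomerisation during aqueous work-up, purification and storage. The fallback carries the alkyne in a capped, purifiable form; it sets out from 8 and returns at 11. Acetylide 10, generated as in step 4, would be quenched with Me3SiCl to give [(2,4-dimethoxy-6-pentylphenoxy)ethynyl]trimethylsilane F4, which should tolerate chromatography and cold storage. Fluoride-induced protodesilylation (Bu4NF, wet THF, −20 °C) would release 11 immediately before step 7, and the crude solution would be used after solvent exchange.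

3. Step 9. The lithiated toluate may condense with unreacted ester, or the amide base may attack the ester carbonyl, so that the benzylic anion is not delivered cleanly to the Weinreb amide. The fallback removes the electrophilic ester; it sets out from 22 and returns at 27, bypassing step 10. Saponification of 22 (KOH, DMSO/H2O, 100 °C) would give 2-(2,4-dimethoxy-6-pentylphenoxy)-4-methoxy-6-methylbenzoic acid F5. Its carboxylate-directed lateral lithiation (LiN(iPr)2, 2.2 equiv, THF, −78 → 0 °C) and acylation of the dianion with 23 would give 2-(2,4-dimethoxy-6-pentylphenoxy)-4-methoxy-6-(2-oxoheptyl)benzoic acid F6. Cyclodehydration of this keto acid (Ac2O, reflux) should give 27.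

Further compounds
F1 | step 7 | ethyl 2,4-dihydroxy-6-methylbenzoate (purchased) | CCOC(=O)c1c(C)cc(O)cc1O
F2 | step 7 | ethyl 2-hydroxy-4-methoxy-6-methylbenzoate | CCOC(=O)c1c(C)cc(OC)cc1O
F3 | step 7 | ethyl 4-methoxy-2-methyl-6-{[(trifluoromethyl)sulfonyl]oxy}benzoate | CCOC(=O)c1c(C)cc(OC)cc1OS(=O)(=O)C(F)(F)F
F4 | step 4 | [(2,4-dimethoxy-6-pentylphenoxy)ethynyl]trimethylsilane | CCCCCc1cc(OC)cc(OC)c1OC#C[Si](C)(C)C
F5 | step 9 | 2-(2,4-dimethoxy-6-pentylphenoxy)-4-methoxy-6-methylbenzoic acid | OC(=O)c1c(C)cc(OC)cc1Oc1c(OC)cc(OC)cc1CCCCC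
F6 | step 9 | 2-(2,4-dimethoxy-6-pentylphenoxy)-4-methoxy-6-(2-oxoheptyl)benzoic acid | CCCCCC(=O)Cc1cc(OC)cc(Oc2c(OC)cc(OC)cc2CCCCC)c1C(O)=O
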